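## Structural features

The target is a chalcone. Ring A is the benzene ring of a 2,3-dihydro-1-benzofuran (numbered O1, C2, C3, C3a, C4 to C7, C7a), ring B is a 4-hydroxyphenyl group, and an (E)-enone with its carbonyl carbon on C7 joins them. Ring A has a phloroglucinol pattern with three different oxygens: a free hydroxyl on C4, a methyl ether on C6 and the ring oxygen O1 on C7a. C3a carries the C3 methylene, C7 the acyl group, and only C5 bears hydrogen. C2 is the single stereocentre, (R), bound to O1, C3 and a 2-hydroxypropan-2-yl group. It has no stereogenic neighbour, so its configuration must be set in the absolute sense. The fragile parts are the enone (Michael acceptor, light-sensitive geometry), the two phenols, the electron-rich ring A (oxidation, electrophilic attack at C5) and the tertiary alcohol beside C2 (dehydration under acid). The real difficulties are the absolute configuration at an isolated C2 and placing the cinnamoyl group at C7, between OMe and O1, not at the electronically similar C5. The key step exploits the position of the C3 methylene on C3a, between the oxygen-bearing carbons C4 and C7a. C3a–CH2 with the C7a oxygen is a latent o-quinone methide, and C2, bonded only to O1, C3 and one exocyclic carbon, can arrive as a one-carbon ylide unit bridging the methide carbon and the carbonyl oxygen.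

## Logic of the disconnections

22 to 21: the two phenolic O–H bonds are exchanged for O–Si bonds. The C7–acyl bond is to be made with an organolithium, which free phenols would quench. Nothing is gained in skeleton, but the next cut becomes possible. The forward step must remove both silyl groups without harming the enone, the tertiary alcohol or C2.

21 to 15 and 18: the C7–C(=O) bond is cut. It is the only C–C bond between ring A and the enone, so the cut gives two halves of similar size, and the (E)-alkene is bought ready-made. The forward step must metalate C7 and not C5 (through 19) and must stop at the ketone (through 20).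

15 to 13: the two C–CH3 bonds of the carbinol are cut, leaving an ester carbon on C2. An ester is what a stabilised ylide delivers, so the side chain shrinks to a carboxylate. The forward step is a double methyl addition through 14 that must not enolise C2.

13 to 5 and 8: the C2–C3 and O1–C2 bonds are cut, which removes the furan ring and the only stereocentre at once. What remains are a benzylic amine and a sulfonium salt, with 9, 10, 11 and 12 as the species in the flask. Two changes are made to the precursor, without changing its skeleton:
- The second phenol is carried as a triisopropylsilyl ether. A free hydroxyl there would make the methide a vinylogous acid that carbonate converts to an unreactive anion, and it would compete for the hydrogen-bond donor. The ether is needed later for the metalation in any case.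
- The amine is N-methylated in the flask, so the methide forms well below room temperature.

The forward step must control C2 absolutely and must favour ylide capture over self-condensation of 10.

5 to 3: the benzylic C–N bond is cut to an aldehyde and dimethylamine, joined through 4. This puts the aminomethyl carbon unambiguously between the two oxygens. The forward reduction must be mild enough not to expel the amine.

3 to 2: one O–Si bond is cut. The two hydroxyls of 2 are equivalent, so only one mono-ether exists. The forward step must stop after one silylation.

2 to 1: the O–CH3 bond at the para oxygen is cut, which leads to a commercial trihydroxybenzaldehyde. The forward step needs para-selective mono-methylation.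

8 to 6 and 7: the S–CH2 bond is cut, giving two commercial liquids. The forward step is a simple S-alkylation.

18 to 17: the O–Si bond on ring B is cut. The forward silylation uses the same silyl group as ring A, so one reagent removes both at the end.

17 to 16: the amide C–N bond is cut, which leads to commercial 4-hydroxycinnamic acid. The forward coupling must tolerate the free phenol.

## Other disconnections considered

Alternative 1: Ring A itself is cut at C7–C7a and C5–C6 and built by a Danheiser benzannulation.
- Forward key step: heating cyclobutenone A2 opens it to a vinylketene, which adds the silylated ynol ether A3 in a [2+2] sense. The vinyl-substituted cyclobutenone reopens, and a six-electron electrocyclisation and tautomerisation give phenol A1. In A1 the hydroxyl is the future O1, the prenyl group sits on C3a, the PMB ether on C4, OMe on C6 and the silyl group marks C7.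
- In favour: every ring position is differentiated in one pericyclic cascade with predictable regiochemistry. The silyl group fixes C7 for ipso-substitution. On the C5/C7 question this is better than the chosen plan, which relies on site-selective metalation. It also needs no selective methylation of a triol, again better.
- Against: the step builds no stereocentre. C2 would still need an asymmetric epoxidation of the prenyl alkene (Shi type) and 5-exo opening by the phenol, with 6-endo chroman formation competing. A2 and A3 are not commercial and need ketene–alkyne chemistry. The prenyl and PMB groups must survive prolonged heating. The ipso-acylation still needs an organometallic step.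
- Comparison: mechanistically the cascade is at least as reliable as the annulation chosen. Structurally it solves the arene and leaves the heterocycle and stereocentre for later, whereas the chosen step makes ring, two bonds and stereocentre together. Step economy is clearly worse, an estimated twelve to fourteen steps against ten.

Alternative 2: C3–C3a and C7a–O1 are cut, joining aryl iodide A5 and enantiopure epoxide A6 in a Catellani-type annulation to A4.
- Forward key step: zerovalent palladium from Pd(OAc)2 and a phosphine inserts into the C–I bond. Norbornene insertion and ortho C–H palladation give a palladacycle, which opens A6 at its CH2 carbon to form C3–C3a. After norbornene extrusion the alkoxide closes the ring by C–O reductive elimination at C7a.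
- In favour: the C2 configuration is bought with A6, and no bond to the stereocentre is broken. Stereochemical security is better than in the chosen plan. The C7 carbon is already present as an ester, so the C5/C7 problem does not arise, also better. The route is convergent.
- Against: the C–H bond to be palladated lies between the iodide carbon and a bulky silyloxy group, a crowded site on an electron-rich arene. The resulting benzoate with two ortho oxygen substituents is hard to convert to the cinnamoyl ketone. A5 needs regioselective iodination and oxygen differentiation, and A6 needs several steps in enantiopure form.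
- Comparison: it is the equal of the chosen plan in forming the ring in one step. It is better in stereocontrol and worse in the demands on the catalytic C–H step. Step economy is estimated similar or slightly worse, eleven to thirteen steps.

Alternative 3: C3a–C3 and O1–C2 are cut. C2, C3 and the three side-chain carbons come from isoprene A9 in an enantioselective palladium heteroannulation of iodophenol A8, giving A7.
- Forward key step: zerovalent palladium from Pd2(dba)3 and a chiral phosphine inserts into the C–I bond. The aryl group adds to the CH2 end of the unsubstituted vinyl group of A9, and the phenoxide attacks the inner carbon of the allyl palladium intermediate, which sets C2.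
- In favour: the C7 acetyl group comes from a commercial trioxygenated acetophenone, so C7 regiochemistry is settled and the chalcone follows by Claisen–Schmidt condensation. A9 supplies five carbons at once. With an estimated seven or eight steps it is better than the chosen plan in step economy.
- Against: the isopropenyl group needs a later Markovnikov hydration before the enone exists. The regiochemistry of insertion into an unsymmetrical diene and the enantioselectivity with a small diene and a chelated iodophenol flanked by two ortho substituents are uncertain. The iodination of the acetophenone must be regioselective.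
- Comparison: in enantiocontrol it is no more and no less certain than the chosen plan, so the two are equal there. The chosen plan is stronger in the simplicity and symmetry of its precursor and in reaching the side-chain oxidation level directly from the ester.

Key step: step 5

Assumption: the sense of induction of the bis-urea catalyst in step 5 cannot be assigned in advance. The catalyst is threo-1,1'-(1,2-diphenylethane-1,2-diyl)bis{3-[3,5-bis(trifluoromethyl)phenyl]urea}, as whichever enantiomer gives the (2R) ester. The (2R) descriptor holds for 13, 15 and 22 alike (O1 > exocyclic carbon > C3 > H), and no structure needed correction.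

## Route

Step 1
Reactants: 1 2,4,6-trihydroxybenzaldehyde
Product: 2 2,6-dihydroxy-4-methoxybenzaldehyde
Conditions: MeI (1.1 equiv), CsHCO3 (1.2 equiv), MeCN, 60 °C, sealed vessel
Reagents that add atoms: iodomethane, CI
Why: Regioselective Williamson ether synthesis; the 4-hydroxyl lies para to the formyl group and outside its chelate, so it is the most acidic and least encumbered, and a hydrogen carbonate base should form and methylate only that phenoxide.

Step 2
Reactants: 2 2,6-dihydroxy-4-methoxybenzaldehyde
Product: 3 2-hydroxy-4-methoxy-6-[(triisopropylsilyl)oxy]benzaldehyde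
Conditions: TIPSCl (1.05 equiv), Et3N, DMAP (cat.), CH2Cl2, 0 °C to rt
Reagents that add atoms: chlorotri(propan-2-yl)silane, CC(C)[Si](Cl)(C(C)C)C(C)C
Why: Phenol silylation; the two hydroxyls are equivalent, so one mono-ether results, and the remaining hydroxyl is then locked in the chelate with the formyl oxygen, which should stop the reaction at the mono-silyl stage.

Step 3
Reactants: 3 2-hydroxy-4-methoxy-6-[(triisopropylsilyl)oxy]benzaldehyde
Product: 5 2-[(dimethylamino)methyl]-5-methoxy-3-[(triisopropylsilyl)oxy]phenol, via iminium phenoxide 4 (not isolated)
Conditions: Me2NH (2 M in THF, 2 equiv), NaBH(OAc)3 (1.5 equiv), ClCH2CH2Cl, rt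
Reagents that add atoms: dimethylamine, CNC
Why: Reductive amination; the salicylaldehyde condenses with the secondary amine to zwitterion 4, which the mild triacetoxyborohydride reduces without touching the aryl silyl ether, and the temperature stays low enough that the Mannich base does not yet lose amine.

Step 4
Reactants: 6 tert-butyl bromoacetate; 7 dimethyl sulfide
Product: 8 (2-tert-butoxy-2-oxoethyl)dimethylsulfonium bromide
Conditions: acetone, rt, 24 h; filtration
Reagents that add atoms: none
Why: SN2 S-alkylation of the sulfide by an activated α-bromo ester; the salt should crystallise from acetone.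

Step 5
Reactants: 5 2-[(dimethylamino)methyl]-5-methoxy-3-[(triisopropylsilyl)oxy]phenol; 8 (2-tert-butoxy-2-oxoethyl)dimethylsulfonium bromide
Product: 13 tert-butyl (2R)-6-methoxy-4-[(triisopropylsilyl)oxy]-2,3-dihydro-1-benzofuran-2-carboxylate, via trimethylammonium iodide 9 (not isolated), via o-quinone methide 10 (not isolated), via sulfonium ylide 11 (not isolated), via sulfonium betaine 12 (not isolated)
Conditions: MeI (1.0 equiv), CH2Cl2, 0 °C to rt; then 8 (1.5 equiv), bis-urea catalyst (10 mol %), Cs2CO3 (2.5 equiv), CH2Cl2/PhMe, −40 to −20 °C
Reagents that add atoms: none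
Why: N-Methylation of 5 gives salt 9, whose phenoxide expels trimethylamine at low temperature to give o-quinone methide 10 (carbonyl at the future C7a, exocyclic CH2 on the future C3a), while Cs2CO3 converts 8 into ester-stabilised ylide 11. Rearomatisation drives conjugate addition of the ylide carbon to the methide CH2 (C2–C3), and phenoxide betaine 12 closes the furan ring by 5-exo-tet intramolecular SN2 displacement of dimethyl sulfide (O1–C2). The closest known reaction type is the [4+1] annulation of o-quinone methides generated in the flask with stabilised sulfonium ylides to 2,3-dihydrobenzofurans under chiral urea catalysis. C2 is the only new stereocentre and arises on the ylide carbon; because the C2–H of 12 is acidic, its configuration is settled in the ring closure, where the bis-urea holds the phenoxide oxygen and the ester carbonyl and one epimer of 12 closes faster (Curtin–Hammett, inversion at C2). The bulky tert-butyl ester should slow enolisation of 13 so the product does not racemise under carbonate. The step needs chemoselectivity for ylide capture over self-condensation of 10; the silyl ether removes the second acidic hydroxyl and lowers ring nucleophilicity, and slow release of 10 from sparingly soluble 9 together with excess 11 keeps 10 scarce. No regiochemical question arises because 10 has a single carbonyl oxygen beside the methide carbon.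

Step 6
Reactants: 13 tert-butyl (2R)-6-methoxy-4-[(triisopropylsilyl)oxy]-2,3-dihydro-1-benzofuran-2-carboxylate
Product: 15 2-[(2R)-6-methoxy-4-[(triisopropylsilyl)oxy]-2,3-dihydro-1-benzofuran-2-yl]propan-2-ol, via methyl ketone 14 (not isolated)
Conditions: MeMgBr (3 equiv), THF, 0 °C to rt; aq NH4Cl
Reagents that add atoms: methylmagnesium bromide, C[Mg]Br
Why: Double Grignard addition to the ester through ketone 14, which is more electrophilic than 13 and is consumed as it forms; the α-aryloxy group activates the carbonyl and the small reagent should add faster than it enolises, so C2, to which no bond is broken, keeps its configuration.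

Step 7
Reactants: 16 (2E)-3-(4-hydroxyphenyl)prop-2-enoic acid (4-hydroxycinnamic acid)
Product: 17 (2E)-3-(4-hydroxyphenyl)-N-methoxy-N-methylprop-2-enamide
Conditions: MeNHOMe·HCl, EDC·HCl, HOBt, N-methylmorpholine, DMF, 0 °C to rt
Reagents that add atoms: N,O-dimethylhydroxylamine hydrochloride, CNOC.Cl
Why: Carbodiimide amide coupling through the benzotriazolyl ester; the amine outcompetes the phenol as acyl acceptor and any aryl ester formed is aminolysed.

Step 8
Reactants: 17 (2E)-3-(4-hydroxyphenyl)-N-methoxy-N-methylprop-2-enamide
Product: 18 (2E)-N-methoxy-N-methyl-3-{4-[(triisopropylsilyl)oxy]phenyl}prop-2-enamide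
Conditions: TIPSCl, imidazole, DMF, rt
Reagents that add atoms: chlorotri(propan-2-yl)silane, CC(C)[Si](Cl)(C(C)C)C(C)C
Why: Phenol silylation; the bulky silyl ether withstands the organolithium step and matches the one on ring A.

Step 9
Reactants: 15 2-[(2R)-6-methoxy-4-[(triisopropylsilyl)oxy]-2,3-dihydro-1-benzofuran-2-yl]propan-2-ol; 18 (2E)-N-methoxy-N-methyl-3-{4-[(triisopropylsilyl)oxy]phenyl}prop-2-enamide
Product: 21 (2E)-1-[(2R)-2-(2-hydroxypropan-2-yl)-6-methoxy-4-[(triisopropylsilyl)oxy]-2,3-dihydro-1-benzofuran-7-yl]-3-{4-[(triisopropylsilyl)oxy]phenyl}prop-2-en-1-one, via dilithio species 19 (not isolated), via tetrahedral adduct 20 (not isolated)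
Conditions: n-BuLi (2.3 equiv), TMEDA, THF, −78 to 0 °C; then 18 (1.2 equiv), −78 to −20 °C; aq NH4Cl
Reagents that add atoms: none
Why: Directed ortho-metalation followed by Weinreb ketone synthesis; the first equivalent of base forms the tertiary alkoxide and the second removes H7, the only ring hydrogen flanked by two unhindered ether oxygens (OMe and O1, with the nearby alkoxide holding lithium), whereas H5 is screened by the triisopropylsilyl ether. Aryllithium 19 adds 1,2 to the amide and chelate 20 holds the ketone back until work-up, so neither a tertiary alcohol nor a conjugate adduct is expected.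

Step 10
Reactants: 21 (2E)-1-[(2R)-2-(2-hydroxypropan-2-yl)-6-methoxy-4-[(triisopropylsilyl)oxy]-2,3-dihydro-1-benzofuran-7-yl]-3-{4-[(triisopropylsilyl)oxy]phenyl}prop-2-en-1-one
Product: 22 (2E)-1-[(2R)-4-hydroxy-2-(2-hydroxypropan-2-yl)-6-methoxy-2,3-dihydro-1-benzofuran-7-yl]-3-(4-hydroxyphenyl)prop-2-en-1-one
Conditions: TBAF (2.5 equiv), AcOH (2.5 equiv), THF, 0 °C
Reagents that add atoms: none
Why: Fluoride cleaves both aryl silyl ethers (fluorodesilylation); the acetic acid buffer keeps the phenols protonated so the enone meets no strong base, and the tertiary alcohol and C2 are untouched.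

## Compound list

1 | 2,4,6-trihydroxybenzaldehyde | O=Cc1c(O)cc(O)cc1O | starting material
2 | 2,6-dihydroxy-4-methoxybenzaldehyde | COc1cc(O)c(C=O)c(O)c1 | intermediate
3 | 2-hydroxy-4-methoxy-6-[(triisopropylsilyl)oxy]benzaldehyde | COc1cc(O)c(C=O)c(O[Si](C(C)C)(C(C)C)C(C)C)c1 | intermediate
4 | 2-[(dimethyliminio)methyl]-5-methoxy-3-[(triisopropylsilyl)oxy]phenolate | C[N+](C)=Cc1c([O-])cc(OC)cc1O[Si](C(C)C)(C(C)C)C(C)C | intermediate
5 | 2-[(dimethylamino)methyl]-5-methoxy-3-[(triisopropylsilyl)oxy]phenol | CN(C)Cc1c(O)cc(OC)cc1O[Si](C(C)C)(C(C)C)C(C)C | intermediate
6 | tert-butyl bromoacetate | BrCC(=O)OC(C)(C)C | starting material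
7 | dimethyl sulfide | CSC | starting material
8 | (2-tert-butoxy-2-oxoethyl)dimethylsulfonium bromide | C[S+](C)CC(=O)OC(C)(C)C.[Br-] | intermediate
9 | 1-{2-hydroxy-4-methoxy-6-[(triisopropylsilyl)oxy]phenyl}-N,N,N-trimethylmethanaminium iodide | C[N+](C)(C)Cc1c(O)cc(OC)cc1O[Si](C(C)C)(C(C)C)C(C)C.[I-] | intermediate
10 | 3-methoxy-6-methylidene-5-[(triisopropylsilyl)oxy]cyclohexa-2,4-dien-1-one | C=C1C(=O)C=C(OC)C=C1O[Si](C(C)C)(C(C)C)C(C)C | intermediate
11 | tert-butyl (dimethyl-λ4-sulfanylidene)acetate (ylide of 8) | C[S+](C)[CH-]C(=O)OC(C)(C)C | intermediate
12 | 2-[3-tert-butoxy-2-(dimethylsulfonio)-3-oxopropyl]-5-methoxy-3-[(triisopropylsilyl)oxy]phenolate | C[S+](C)C(Cc1c([O-])cc(OC)cc1O[Si](C(C)C)(C(C)C)C(C)C)C(=O)OC(C)(C)C | intermediate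
13 | tert-butyl (2R)-6-methoxy-4-[(triisopropylsilyl)oxy]-2,3-dihydro-1-benzofuran-2-carboxylate | COc1cc(O[Si](C(C)C)(C(C)C)C(C)C)c2c(c1)O[C@@H](C(=O)OC(C)(C)C)C2 | intermediate
14 | 1-[(2R)-6-methoxy-4-[(triisopropylsilyl)oxy]-2,3-dihydro-1-benzofuran-2-yl]ethan-1-one | COc1cc(O[Si](C(C)C)(C(C)C)C(C)C)c2c(c1)O[C@@H](C(C)=O)C2 | intermediate
15 | 2-[(2R)-6-methoxy-4-[(triisopropylsilyl)oxy]-2,3-dihydro-1-benzofuran-2-yl]propan-2-ol | COc1cc(O[Si](C(C)C)(C(C)C)C(C)C)c2c(c1)O[C@@H](C(C)(C)O)C2 | intermediate
16 | (2E)-3-(4-hydroxyphenyl)prop-2-enoic acid | O=C(O)/C=C/c1ccc(O)cc1 | starting material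
17 | (2E)-3-(4-hydroxyphenyl)-N-methoxy-N-methylprop-2-enamide | CON(C)C(=O)/C=C/c1ccc(O)cc1 | intermediate
18 | (2E)-N-methoxy-N-methyl-3-{4-[(triisopropylsilyl)oxy]phenyl}prop-2-enamide | CON(C)C(=O)/C=C/c1ccc(O[Si](C(C)C)(C(C)C)C(C)C)cc1 | intermediate
19 | lithium 2-[(2R)-7-lithio-6-methoxy-4-[(triisopropylsilyl)oxy]-2,3-dihydro-1-benzofuran-2-yl]propan-2-olate | COc1cc(O[Si](C(C)C)(C(C)C)C(C)C)c2c(c1[Li])O[C@@H](C(C)(C)O[Li])C2 | intermediate
20 | dilithium salt of the N-methoxy-N-methyl hemiaminal formed from 19 and 18 (carbinol centre undefined) | COc1cc(O[Si](C(C)C)(C(C)C)C(C)C)c2c(c1C(O[Li])(N(C)OC)/C=C/c1ccc(O[Si](C(C)C)(C(C)C)C(C)C)cc1)O[C@@H](C(C)(C)O[Li])C2 | intermediate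
21 | (2E)-1-[(2R)-2-(2-hydroxypropan-2-yl)-6-methoxy-4-[(triisopropylsilyl)oxy]-2,3-dihydro-1-benzofuran-7-yl]-3-{4-[(triisopropylsilyl)oxy]phenyl}prop-2-en-1-one | COc1cc(O[Si](C(C)C)(C(C)C)C(C)C)c2c(c1C(=O)/C=C/c1ccc(O[Si](C(C)C)(C(C)C)C(C)C)cc1)O[C@@H](C(C)(C)O)C2 | intermediate
22 | (2E)-1-[(2R)-4-hydroxy-2-(2-hydroxypropan-2-yl)-6-methoxy-2,3-dihydro-1-benzofuran-7-yl]-3-(4-hydroxyphenyl)prop-2-en-1-one | COc1cc(O)c2c(c1C(=O)/C=C/c1ccc(O)cc1)O[C@@H](C(C)(C)O)C2 | target

## Step count and least certain steps

Total step count: 10. Longest linear sequence: 7 steps (steps 1, 2, 3, 5, 6, 9, 10, from 1 to 22). Step 4 and steps 7 and 8 are side branches.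

Step 5 (key step). The most likely failure is low enantio-induction. The stereocentre forms on the ylide carbon with no neighbouring stereocentre to relay it, and betaine 12 can epimerise at C2 before it closes, so the catalyst must discriminate in the ring closure itself. A second failure is loss of material by self-condensation of methide 10 with the electron-rich rings present. The fallback runs the annulation of 5 and 8 without the chiral catalyst (MeI, then Cs2CO3, MeCN, rt), which should give racemic tert-butyl 6-methoxy-4-[(triisopropylsilyl)oxy]-2,3-dihydro-1-benzofuran-2-carboxylate F1. Preparative chromatography of F1 on a polysaccharide-based chiral stationary phase rejoins the route at 13. The antipode, tert-butyl (2S)-6-methoxy-4-[(triisopropylsilyl)oxy]-2,3-dihydro-1-benzofuran-2-carboxylate F2, should be convertible back to F1 by base-mediated enolisation and can be resubmitted.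

Step 9. The most likely failure is poor acyl transfer. The hindered, basic dianion 19 may deprotonate the amide or attack its N-methoxy group instead of adding to the carbonyl, and metalation beside a lithium alkoxide may be incomplete. The fallback reduces 18 with i-Bu2AlH (THF, −78 °C) to (2E)-3-{4-[(triisopropylsilyl)oxy]phenyl}prop-2-enal F3. Adding 19, generated from 15 as before, to this more electrophilic and non-enolisable aldehyde should give (2E)-1-[(2R)-2-(2-hydroxypropan-2-yl)-6-methoxy-4-[(triisopropylsilyl)oxy]-2,3-dihydro-1-benzofuran-7-yl]-3-{4-[(triisopropylsilyl)oxy]phenyl}prop-2-en-1-ol F4 as a mixture of carbinol epimers. Oxidising the allylic, benzylic alcohol with MnO2 (CH2Cl2, rt) rejoins the route at 21.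

Step 1. The most likely failure is over-alkylation at a second oxygen or ring C-methylation, because all three hydroxyls are acidic and the ring is nucleophilic. The fallback methylates 1 exhaustively (Me2SO4, K2CO3, acetone) to 2,4,6-trimethoxybenzaldehyde F5, which is also commercial. AlCl3 in CH2Cl2 should then cleave only the two methyl ethers that chelate the formyl oxygen, which rejoins the route at 2.

Step 6. The most likely failure is enolisation at C2. The Grignard reagent may act as a base on the hindered tert-butyl ester or on ketone 14, eroding enantiopurity, or the reaction may stall at 14. The fallback cleaves the ester of 13 with TMSOTf and 2,6-lutidine, followed by aqueous work-up, to (2R)-6-methoxy-4-[(triisopropylsilyl)oxy]-2,3-dihydro-1-benzofuran-2-carboxylic acid F6. MeLi (THF, −78 to 0 °C) converts the carboxylate, which does not enolise at C2, into ketone 14 on quench. MeMgBr with CeCl3 at −78 °C then adds to isolated 14, which rejoins the route at 15.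

## Further compounds

F1 | step 5 | tert-butyl (2RS)-6-methoxy-4-[(triisopropylsilyl)oxy]-2,3-dihydro-1-benzofuran-2-carboxylate | COc1cc(O[Si](C(C)C)(C(C)C)C(C)C)c2c(c1)OC(C(=O)OC(C)(C)C)C2
F2 | step 5 | tert-butyl (2S)-6-methoxy-4-[(triisopropylsilyl)oxy]-2,3-dihydro-1-benzofuran-2-carboxylate | COc1cc(O[Si](C(C)C)(C(C)C)C(C)C)c2c(c1)O[C@H](C(=O)OC(C)(C)C)C2
F3 | step 9 | (2E)-3-{4-[(triisopropylsilyl)oxy]phenyl}prop-2-enal | O=C/C=C/c1ccc(O[Si](C(C)C)(C(C)C)C(C)C)cc1
F4 | step 9 | (2E)-1-[(2R)-2-(2-hydroxypropan-2-yl)-6-methoxy-4-[(triisopropylsilyl)oxy]-2,3-dihydro-1-benzofuran-7-yl]-3-{4-[(triisopropylsilyl)oxy]phenyl}prop-2-en-1-ol | COc1cc(O[Si](C(C)C)(C(C)C)C(C)C)c2c(c1C(O)/C=C/c1ccc(O[Si](C(C)C)(C(C)C)C(C)C)cc1)O[C@@H](C(C)(C)O)C2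
F5 | step 1 | 2,4,6-trimethoxybenzaldehyde | COc1cc(OC)c(C=O)c(OC)c1
F6 | step 6 | (2R)-6-methoxy-4-[(triisopropylsilyl)oxy]-2,3-dihydro-1-benzofuran-2-carboxylic acid | COc1cc(O[Si](C(C)C)(C(C)C)C(C)C)c2c(c1)O[C@@H](C(=O)O)C2
A1 | alternative 1 | 5-methoxy-3-[(4-methoxybenzyl)oxy]-2-(3-methylbut-2-en-1-yl)-6-(trimethylsilyl)phenol | COc1cc(OCc2ccc(OC)cc2)c(CC=C(C)C)c(O)c1[Si](C)(C)C
A2 | alternative 1 | 3-[(4-methoxybenzyl)oxy]-4-(3-methylbut-2-en-1-yl)cyclobut-2-en-1-one | O=C1C=C(OCc2ccc(OC)cc2)C1CC=C(C)C
A3 | alternative 1 | (methoxyethynyl)trimethylsilane | COC#C[Si](C)(C)C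
A4 | alternative 2 | methyl (2R)-6-methoxy-2-{2-[(triethylsilyl)oxy]propan-2-yl}-4-[(triisopropylsilyl)oxy]-2,3-dihydro-1-benzofuran-7-carboxylate | COC(=O)c1c(OC)cc(O[Si](C(C)C)(C(C)C)C(C)C)c2c1O[C@@H](C(C)(C)O[Si](CC)(CC)CC)C2
A5 | alternative 2 | methyl 2-iodo-6-methoxy-4-[(triisopropylsilyl)oxy]benzoate | COC(=O)c1c(I)cc(O[Si](C(C)C)(C(C)C)C(C)C)cc1OC
A6 | alternative 2 | triethyl({2-[(2R)-oxiran-2-yl]propan-2-yl}oxy)silane | O1[C@@H](C(C)(C)O[Si](CC)(CC)CC)C1
A7 | alternative 3 | 1-[(2R)-6-methoxy-4-(methoxymethoxy)-2-(prop-1-en-2-yl)-2,3-dihydro-1-benzofuran-7-yl]ethan-1-one | COc1cc(OCOC)c2c(c1C(C)=O)O[C@@H](C(C)=C)C2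
A8 | alternative 3 | 1-[2-hydroxy-3-iodo-6-methoxy-4-(methoxymethoxy)phenyl]ethan-1-one | CC(=O)c1c(O)c(I)c(OCOC)cc1OC
A9 | alternative 3 | 2-methylbuta-1,3-diene (isoprene) | C=CC(C)=C
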